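(The numbers in the tables were generated by integration on assumed constants.)

Temperature runs two clocks in these flasks, one for the work of G and one for its death, so which flask ends ahead needs a reckoning.

in all of them: Z 0.102 M

| charge | L | X | G | temperature | remark | time |
|---|---|---|---|---|---|---|
| theta | 0.085 M | 0.085 M | 8.5 mM | −5 °C | run made earlier |  |
| epsilon | 0.13 M | 0.13 M | 8.5 mM | 12 °C | run made earlier |  |
| beta | 0.17 M | 0.17 M | 4.2 mM | −5 °C | run made earlier |  |
| Wednesday's | 0.17 M | 0.17 M | 8.5 mM |  | at 25 °C until 3.0 d, from then on at 0 °C | 10 d |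
| Thursday's | 0.17 M | 0.17 M | 8.5 mM | 0 °C |  | 10 d |
| Tuesday's | 0.17 M | 0.17 M | 8.5 mM | 25 °C |  | 10 d |

| run | time / d | E / % | L / % |
|---|---|---|---|
| theta | 0.833 | 6.7 | 43.6 |
| theta | 1.67 | 11.0 | 39.2 |
| theta | 3.00 | 17.3 | 34.2 |
| theta | 5.00 | 22.9 | 27.6 |
| theta | 10.0 | 30.5 | 18.6 |
| epsilon | 0.500 | 8.0 | 41.6 |
| epsilon | 0.833 | 11.4 | 37.8 |
| epsilon | 1.67 | 17.4 | 32.9 |
| epsilon | 3.00 | 22.2 | 28.2 |
| epsilon | 6.00 | 26.4 | 23.4 |
| beta | 2.08 | 7.1 | 43.0 |
| beta | 4.00 | 11.1 | 39.3 |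
| beta | 6.00 | 14.2 | 35.9 |
| beta | 8.00 | 17.0 | 33.2 |
| beta | 10.0 | 18.6 | 31.7 |

(scatter of a reading: 0.3 percentage points)

- the best flask by amount of E, in percent of the L and X together charged; "all alike" if 1.5 percentage points covers them all (Wednesday's / Thursday's / Tuesday's / all alike)
- amount of E at the end, in percent of the L and X together charged, Wednesday's
- amount of E at the end, in percent of the L and X together charged, Thursday's
- amount of E at the end, in percent of the L and X together charged, Tuesday's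

- G is single-handed; L and X are mirror images of each other, charged as a racemate, each of them at the stated concentration
- steps that have been proposed: G -> J; 2 G -> Q; Z + G + X -> G + D; Z + G + L -> G + E

In the theta run E and L add up to 49.1 % at 10.0 d, so we read L as going to E. X and D were not read, so we assume that X is hardly touched, as in a kinetic resolution. Let l and z be the fractions of L and Z left, with Z lost to D neglected, and let κ be the rate of L's loss per unit of Z. Then

W = ln(l/z) / (cL − cZ), and with G dying at first-order rate d, W(t) = κ(1 − e^(−dt))/d.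

Early, W grows as κt; late, it stops at κ/d. Readings at t and at double t give e^(−dt) as their ratio less 1.

Taking l from L and E together, theta has W = 7.61 M⁻¹ at 5.00 d and 14.1 M⁻¹ at 10.0 d, which gives d = 0.0317 d⁻¹ and κ = 1.64 M⁻¹ d⁻¹. Epsilon has 8.68 M⁻¹ at 3.00 d and 13.2 M⁻¹ at 6.00 d, which gives d = 0.215 d⁻¹ and κ = 3.92 M⁻¹ d⁻¹. Straight Arrhenius lines through these give

at 0 °C: κ = 2.15 M⁻¹ d⁻¹, d = 0.0571 d⁻¹;
at 25 °C: κ = 7.14 M⁻¹ d⁻¹, d = 0.802 d⁻¹.

In our reckoning Thursday's G lives 17.5 d, longer than the run, and reaches W = 16.4 M⁻¹. This W, the catalyst's exposure, is the summed working power of G over a run. Tuesday's G lives 1.25 d, so it stops at 8.90 M⁻¹, and Wednesday's reaches 9.22 M⁻¹. Inverting W, we expect E of 25.1 % on Thursday's, 20.6 % on Wednesday's and 20.3 % on Tuesday's.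

The forecast also picks Thursday's, with 24.5 % (22.5 % to 26.5 %), 21 % (18.5 % to 23.5 %) for Wednesday's and 20.5 % (17.5 % to 23 %) for Tuesday's, on these grounds: “Catalyst death outruns the gain in rate when warm”. On Thursday's it differs from ours by 0.60 percentage points.

Thursday's gives 24.5 %, more than Wednesday's 20.5 % and Tuesday's 20.6 %.

    G → J (k = 3.08 × 10⁻⁴ min⁻¹, Ea = 94.0 kJ mol⁻¹)
    2 G → Q (k = 0.0270 M⁻¹ min⁻¹, Ea = 77.0 kJ mol⁻¹)
    Z + G + X → G + D (k = 0.0883 M⁻² min⁻¹, Ea = 58.0 kJ mol⁻¹)
    Z + G + L → G + E (k = 0.662 M⁻² min⁻¹, Ea = 35.0 kJ mol⁻¹)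
    (constants at 25 °C)

At 10.0 d Thursday's keeps 64.1 % of its G and Tuesday's 0.479 %. Thursday's E corresponds to W = 15.1 M⁻¹, against our 16.4 M⁻¹. A neighbour, Thursday's flask with Z at 0.41 M, also holds G at 64.1 %. Lending it our 16.4 M⁻¹ leaves l = 1.16 %, and that neighbour holds 1.2 % of its charged L.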